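**Retrosynthetic overview**

1. The target, epioritin-(4β→6)-epimesquitol-4β-ol, comes from global hydrogenolysis of its hepta-O-benzyl ether; the lower-unit 4β-OH comes from buffered, silver-assisted hydrolysis of a 4β-arylsulfanyl group (water enters trans to 3-OH).
2. The interflavanyl C4–C6 bond comes from an acid-catalysed SN1 coupling of the proanthocyanidin type: the all-cis flavan-3,4-diol of the upper unit (C4 electrophile) with C6 of the lower-unit 4β-thioether, whose C–S bond is inert to hard Lewis acid.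
3. Each pyran ring comes from the same key step: racemic dihydroflavonol → (2R,3R,4R)-all-cis-flavan-3,4-diol, by reversible chalcone-isomerase-type oxa-Michael ring opening and closure drained by asymmetric transfer hydrogenation (reductase-type). C2, C3 and C4 are set together.
4. The dihydroflavonols come from 2′-hydroxychalcones by oxidative oxa-Michael cyclisation (interrupted Algar–Flynn–Oyamada); the chalcones come from Claisen–Schmidt condensation of one benzylated gallacetophenone with two benzaldehydes.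
5. Ring order: ring C (upper unit) and ring F (lower unit) are closed in parallel on separate chalcones, first racemically, then again in the stereo-defining key step. The two flavans are joined afterwards; no ring is formed after the coupling.

Assumption: α/β refer to the usual flavan drawing (ring A left, ring oxygen on top), in which the 2-aryl group of these 2R compounds is α; racemates are given with one enantiomer in the SMILES.

**Route**

Step 1
Reactants: 1 gallacetophenone [1-(2,3,4-trihydroxyphenyl)ethanone]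
Product: 2 1-[3,4-bis(benzyloxy)-2-hydroxyphenyl]ethanone
Conditions: BnBr (2.1 equiv), K2CO3 (2.2 equiv), DMF, rt, 16 h
Reagents that add atoms: benzyl bromide, BrCc1ccccc1
Why: Williamson etherification; the 2-OH is hydrogen-bonded to the acetyl C=O and is the least nucleophilic, so the 4-OH and 3-OH are benzylated selectively.

Step 2
Reactants: 2 1-[3,4-bis(benzyloxy)-2-hydroxyphenyl]ethanone; 3 4-(benzyloxy)benzaldehyde
Product: 4 (E)-1-[3,4-bis(benzyloxy)-2-hydroxyphenyl]-3-[4-(benzyloxy)phenyl]prop-2-en-1-one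
Conditions: KOH (50% aq, 6 equiv), EtOH/THF, rt, 36 h; then 1 M HCl
Reagents that add atoms: none
Why: Claisen–Schmidt condensation; E1cB dehydration of the aldol gives only the (E)-enone, and benzyl ethers are stable to base.

Step 3
Reactants: 2 1-[3,4-bis(benzyloxy)-2-hydroxyphenyl]ethanone; 5 3,4-bis(benzyloxy)benzaldehyde
Product: 6 (E)-1-[3,4-bis(benzyloxy)-2-hydroxyphenyl]-3-[3,4-bis(benzyloxy)phenyl]prop-2-en-1-one
Conditions: KOH (50% aq, 6 equiv), EtOH/THF, rt, 36 h; then 1 M HCl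
Reagents that add atoms: none
Why: Claisen–Schmidt condensation as in step 2, giving the (E)-chalcone of the lower unit.

Step 4
Reactants: 4 (E)-chalcone of the upper unit
Product: 7 (±)-trans-7,8-bis(benzyloxy)-2-[4-(benzyloxy)phenyl]-3-hydroxychroman-4-one
Conditions: 30% aq H2O2 (3 equiv), 2 M NaOH (2.5 equiv), MeOH/THF 1:1, 0 °C, 2 h; AcOH quench
Reagents that add atoms: hydrogen peroxide, OO
Why: Algar–Flynn–Oyamada reaction stopped at the dihydroflavonol by working at 0 °C: 6-endo oxa-Michael attack of the 2′-phenoxide with oxygenation of C3 by peroxide (chalcone → flavanone → dihydroflavonol in one flask); the product is racemic and 2,3-trans (both substituents equatorial), and both centres are set again in step 6.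

Step 5
Reactants: 6 (E)-chalcone of the lower unit
Product: 8 (±)-trans-7,8-bis(benzyloxy)-2-[3,4-bis(benzyloxy)phenyl]-3-hydroxychroman-4-one
Conditions: 30% aq H2O2 (3 equiv), 2 M NaOH (2.5 equiv), MeOH/THF 1:1, 0 °C, 2 h; AcOH quench
Reagents that add atoms: hydrogen peroxide, OO
Why: interrupted Algar–Flynn–Oyamada oxidative oxa-Michael cyclisation as in step 4; racemic 2,3-trans product whose centres are set again in step 7.

Step 6
Reactants: 7 (±)-trans-dihydroflavonol of the upper unit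
Product: 11 (2R,3R,4R)-7,8-bis(benzyloxy)-2-[4-(benzyloxy)phenyl]-3,4-dihydro-2H-chromene-3,4-diol, via ring-opened α-hydroxychalcone 9 (not isolated), via 2,3-cis-dihydroflavonol 10 (not isolated)
Conditions: RuCl[(S,S)-TsDPEN](p-cymene) (3 mol%), HCO2H (5 equiv)/DBU (5.5 equiv), DMF, 40 °C, Ar, 24 h
Reagents that add atoms: none
Why: Proposed new method: in the basic formate medium C3–H of 7 is removed reversibly, and the enediolate either reprotonates (C3 epimerisation) or expels the C2 phenoxide (E1cB retro-oxa-Michael) to 9, which recloses by 6-endo oxa-Michael addition (the chalcone-isomerase ring closure), so all four dihydroflavonol stereoisomers interconvert; the (S,S)-ruthenium hydride adds to the β-face of C4 (4α-OH, the same facial sense as its (S)-chroman-4-ol reduction) and does so fastest for the one isomer in which that face is anti to both the 2-aryl and the 3-OH group, the (2R,3S)-cis ketone 10, so Curtin–Hammett funnelling gives the all-cis diol and sets C2, C3 and C4 together; the closest known chemistry is the Noyori–Ikariya dynamic kinetic resolution by asymmetric transfer hydrogenation of benzoin and of 3-substituted chroman-4-ones (cis alcohols) and the transfer-hydrogenative kinetic resolution of flavanones to 2,4-cis-flavan-4-ols.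

Step 7
Reactants: 8 (±)-trans-dihydroflavonol of the lower unit
Product: 14 (2R,3R,4R)-7,8-bis(benzyloxy)-2-[3,4-bis(benzyloxy)phenyl]-3,4-dihydro-2H-chromene-3,4-diol, via ring-opened α-hydroxychalcone 12 (not isolated), via 2,3-cis-dihydroflavonol 13 (not isolated)
Conditions: RuCl[(S,S)-TsDPEN](p-cymene) (3 mol%), HCO2H (5 equiv)/DBU (5.5 equiv), DMF, 40 °C, Ar, 24 h
Reagents that add atoms: none
Why: Proposed new method: as in step 6, base-mediated C3 epimerisation and E1cB ring opening to 12 with 6-endo oxa-Michael reclosure equilibrate all stereoisomers of 8, and the (S,S)-ruthenium hydride reduces fastest the (2R,3S)-cis ketone 13, whose C4 β-face is anti to both the 2-aryl and the 3-OH group, giving the all-cis (2R,3R,4R)-diol with C2, C3 and C4 set together; the closest known chemistry is the Noyori–Ikariya dynamic kinetic resolution of benzoin and of 3-substituted chroman-4-ones and the kinetic resolution of flavanones by asymmetric transfer hydrogenation.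

Step 8
Reactants: 14 all-cis diol of the lower unit
Product: 15 (2R,3S,4S)-7,8-bis(benzyloxy)-2-[3,4-bis(benzyloxy)phenyl]-4-[(2,6-dimethylphenyl)sulfanyl]-3,4-dihydro-2H-chromen-3-ol
Conditions: 2,6-Me2C6H3SH (5 equiv), Sc(OTf)3 (10 mol%), CH2Cl2, −20 → 0 °C
Reagents that add atoms: 2,6-dimethylbenzenethiol, Cc1cccc(C)c1S
Why: Lewis-acid SN1 thiolysis of the benzylic 4-OH (the reaction used to degrade proanthocyanidins); the thiol attacks the C4 cation on the β-face, anti to the axial 3-OH, giving the 2,3-cis-3,4-trans thioether, which blocks C4 of the lower unit and is inert to hard acids.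

Step 9
Reactants: 11 all-cis diol of the upper unit; 15 lower-unit 4β-thioether
Product: 16 hepta-O-benzyl (4β→6) dimer carrying the 4β-(2,6-dimethylphenyl)sulfanyl group on the lower unit
Conditions: 15 (3 equiv), Sc(OTf)3 (10 mol%), 4 Å MS, CH2Cl2, −40 → 0 °C, slow addition of 11
Reagents that add atoms: none
Why: dehydrative Friedel–Crafts alkylation (proanthocyanidin-type SN1 coupling): the 4-OH of 11 ionises and C6 of 15 (para to the ring oxygen, ortho to 7-OBn, the most nucleophilic carbon) attacks C4 from the β-face, anti to the axial 3-OH, which sets the upper C4 as 3,4-trans; O-alkylation is reversible under the acid and the C–S bond of 15 is untouched.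

Step 10
Reactants: 16 dimer thioether
Product: 17 hepta-O-benzyl ether of the target (lower unit 2,3-cis-3,4-trans diol)
Conditions: AgBF4 (2 equiv), 2,6-di-tert-butylpyridine (2.5 equiv), THF/H2O 10:1, 0 °C, dark
Reagents that add atoms: water, O
Why: thiophilic silver activation of the benzylic thioether (SN1 solvolysis, as used for 4-thioethers of flavans); water captures the lower-unit C4 cation from the β-face, trans to the 3-OH, and the buffer prevents re-ionisation, so the 4β-OH is formed under kinetic control.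

Step 11
Reactants: 17 hepta-O-benzyl ether of the target
Product: 18 epioritin-(4β→6)-epimesquitol-4β-ol (target)
Conditions: H2 (1 atm), Pd(OH)2/C, THF/H2O 4:1, rt, 3 h; filter; lyophilise
Reagents that add atoms: none
Why: hydrogenolysis of seven aryl benzyl ethers; the neutral, alcohol-free medium and short reaction time keep the labile benzylic 4β-OH (no 4-O-alkyl ether, no C4 epimerisation) and the pyran C–O bonds intact, and no stereocentre is touched.

**Compound list**

1 | gallacetophenone, 1-(2,3,4-trihydroxyphenyl)ethanone | CC(=O)c1ccc(O)c(O)c1O | starting material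
2 | 1-[3,4-bis(benzyloxy)-2-hydroxyphenyl]ethanone | CC(=O)c1ccc(OCc2ccccc2)c(OCc2ccccc2)c1O | intermediate
3 | 4-(benzyloxy)benzaldehyde | O=Cc1ccc(OCc2ccccc2)cc1 | starting material
4 | (E)-1-[3,4-bis(benzyloxy)-2-hydroxyphenyl]-3-[4-(benzyloxy)phenyl]prop-2-en-1-one | O=C(/C=C/c1ccc(OCc2ccccc2)cc1)c1ccc(OCc2ccccc2)c(OCc2ccccc2)c1O | intermediate
5 | 3,4-bis(benzyloxy)benzaldehyde | O=Cc1ccc(OCc2ccccc2)c(OCc2ccccc2)c1 | starting material
6 | (E)-1-[3,4-bis(benzyloxy)-2-hydroxyphenyl]-3-[3,4-bis(benzyloxy)phenyl]prop-2-en-1-one | O=C(/C=C/c1ccc(OCc2ccccc2)c(OCc2ccccc2)c1)c1ccc(OCc2ccccc2)c(OCc2ccccc2)c1O | intermediate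
7 | (±)-trans-7,8-bis(benzyloxy)-2-[4-(benzyloxy)phenyl]-3-hydroxychroman-4-one, (2R,3R) enantiomer drawn | O=C1c2ccc(OCc3ccccc3)c(OCc3ccccc3)c2O[C@H](c2ccc(OCc3ccccc3)cc2)[C@H]1O | intermediate
8 | (±)-trans-7,8-bis(benzyloxy)-2-[3,4-bis(benzyloxy)phenyl]-3-hydroxychroman-4-one, (2R,3R) enantiomer drawn | O=C1c2ccc(OCc3ccccc3)c(OCc3ccccc3)c2O[C@H](c2ccc(OCc3ccccc3)c(OCc3ccccc3)c2)[C@H]1O | intermediate
9 | (Z)-1-[3,4-bis(benzyloxy)-2-hydroxyphenyl]-3-[4-(benzyloxy)phenyl]-2-hydroxyprop-2-en-1-one (ring-opened α-hydroxychalcone) | O=C(/C(O)=C/c1ccc(OCc2ccccc2)cc1)c1ccc(OCc2ccccc2)c(OCc2ccccc2)c1O | intermediate (not isolated)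
10 | (2R,3S)-7,8-bis(benzyloxy)-2-[4-(benzyloxy)phenyl]-3-hydroxychroman-4-one (2,3-cis) | O=C1c2ccc(OCc3ccccc3)c(OCc3ccccc3)c2O[C@H](c2ccc(OCc3ccccc3)cc2)[C@@H]1O | intermediate (not isolated)
11 | (2R,3R,4R)-7,8-bis(benzyloxy)-2-[4-(benzyloxy)phenyl]-3,4-dihydro-2H-chromene-3,4-diol (2,3-cis-3,4-cis; tri-O-benzylteracacidin) | O[C@H]1[C@@H](O)[C@@H](c2ccc(OCc3ccccc3)cc2)Oc2c1ccc(OCc1ccccc1)c2OCc1ccccc1 | intermediate
12 | (Z)-1-[3,4-bis(benzyloxy)-2-hydroxyphenyl]-3-[3,4-bis(benzyloxy)phenyl]-2-hydroxyprop-2-en-1-one (ring-opened α-hydroxychalcone) | O=C(/C(O)=C/c1ccc(OCc2ccccc2)c(OCc2ccccc2)c1)c1ccc(OCc2ccccc2)c(OCc2ccccc2)c1O | intermediate (not isolated)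
13 | (2R,3S)-7,8-bis(benzyloxy)-2-[3,4-bis(benzyloxy)phenyl]-3-hydroxychroman-4-one (2,3-cis) | O=C1c2ccc(OCc3ccccc3)c(OCc3ccccc3)c2O[C@H](c2ccc(OCc3ccccc3)c(OCc3ccccc3)c2)[C@@H]1O | intermediate (not isolated)
14 | (2R,3R,4R)-7,8-bis(benzyloxy)-2-[3,4-bis(benzyloxy)phenyl]-3,4-dihydro-2H-chromene-3,4-diol (2,3-cis-3,4-cis; tetra-O-benzylmelacacidin) | O[C@H]1[C@@H](O)[C@@H](c2ccc(OCc3ccccc3)c(OCc3ccccc3)c2)Oc2c1ccc(OCc1ccccc1)c2OCc1ccccc1 | intermediate
15 | (2R,3S,4S)-7,8-bis(benzyloxy)-2-[3,4-bis(benzyloxy)phenyl]-4-[(2,6-dimethylphenyl)sulfanyl]-3,4-dihydro-2H-chromen-3-ol (2,3-cis-3,4-trans) | Cc1cccc(C)c1S[C@@H]1[C@@H](O)[C@@H](c2ccc(OCc3ccccc3)c(OCc3ccccc3)c2)Oc2c1ccc(OCc1ccccc1)c2OCc1ccccc1 | intermediate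
16 | (2R,3S,4S)-7,8-bis(benzyloxy)-2-[3,4-bis(benzyloxy)phenyl]-6-{(2R,3R,4R)-7,8-bis(benzyloxy)-2-[4-(benzyloxy)phenyl]-3-hydroxy-3,4-dihydro-2H-chromen-4-yl}-4-[(2,6-dimethylphenyl)sulfanyl]-3,4-dihydro-2H-chromen-3-ol (both units 2,3-cis-3,4-trans) | c1ccccc1COc1ccc([C@H]2Oc3c(ccc(OCc5ccccc5)c3OCc3ccccc3)[C@H](c3cc4c(c(OCc5ccccc5)c3OCc3ccccc3)O[C@H](c3ccc(OCc5ccccc5)c(OCc5ccccc5)c3)[C@H](O)[C@H]4Sc3c(C)cccc3C)[C@H]2O)cc1 | intermediate
17 | (2R,3R,4S)-7,8-bis(benzyloxy)-2-[3,4-bis(benzyloxy)phenyl]-6-{(2R,3R,4R)-7,8-bis(benzyloxy)-2-[4-(benzyloxy)phenyl]-3-hydroxy-3,4-dihydro-2H-chromen-4-yl}-3,4-dihydro-2H-chromene-3,4-diol (hepta-O-benzyl ether of 18) | c1ccccc1COc1ccc([C@H]2Oc3c(ccc(OCc5ccccc5)c3OCc3ccccc3)[C@H](c3cc4c(c(OCc5ccccc5)c3OCc3ccccc3)O[C@H](c3ccc(OCc5ccccc5)c(OCc5ccccc5)c3)[C@H](O)[C@H]4O)[C@H]2O)cc1 | intermediate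
18 | (2R,3R,4S)-2-(3,4-dihydroxyphenyl)-6-[(2R,3R,4S)-3,7,8-trihydroxy-2-(4-hydroxyphenyl)-3,4-dihydro-2H-chromen-4-yl]-3,4-dihydro-2H-chromene-3,4,7,8-tetrol, epioritin-(4β→6)-epimesquitol-4β-ol | Oc1ccc([C@H]2Oc3c(ccc(O)c3O)[C@H](c3cc4c(c(O)c3O)O[C@H](c3ccc(O)c(O)c3)[C@H](O)[C@H]4O)[C@H]2O)cc1 | target

**Step count and risks**

Total steps: 11. Longest linear sequence: 8 steps (1 → 2 → 6 → 8 → 14 → 15 → 16 → 17 → 18; steps 1, 3, 5, 7, 8, 9, 10, 11).

The three steps most likely to fail: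

Step 6. The stereoconvergent ring opening, reclosure and reduction has no direct precedent. It can fail in three ways:
- stereomutation of 7 is slower than reduction of the mismatched trans isomers, which gives 2,3-trans diols;
- the open-chain 9 (or its 1,2-diketone tautomer) is reduced;
- the base oxidises 7 to the flavonol or contracts the ring.

If only C3 epimerises, the (2R) half of 7 still funnels to 11, with at most 50% yield.

Fallback, setting out from 4 and coming back at 16: NaOAc in refluxing EtOH closes 4 to the racemic flavanone F1. RuCl[(S,S)-TsDPEN](p-cymene), HCO2H/Et3N 5:2, EtOAc, rt reduces only its (2S) enantiomer (kinetic resolution, no epimerisation needed) to the 2,4-cis-flavan-4-ol F2. p-TsOH (cat.), toluene, 60 °C dehydrates it to the flav-3-ene F3. NBS in THF/H2O at 0 °C adds bromine anti to the 2-aryl group and water at the benzylic C4, giving the trans-bromohydrin F4. K2CO3 in acetone closes the syn-epoxide F5, with its oxygen on the face of the 2-aryl group. Sc(OTf)3-catalysed Friedel–Crafts opening of F5 at C4 by C6 of 15, with inversion, gives 16 directly with the same 3α-OH/4β-aryl arrangement; 7 and 11 are bypassed.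

Step 7. It is the same unprecedented transformation, run on the less soluble tetrabenzyl series, and its product is needed in threefold excess for step 9.

Fallback, setting out from 6 and coming back at 15: NaOAc in refluxing EtOH gives the racemic flavanone F6. The same kinetic resolution with RuCl[(S,S)-TsDPEN](p-cymene), HCO2H/Et3N gives the 2,4-cis-flavan-4-ol F7. Dehydration (p-TsOH cat., toluene, 60 °C) gives the flav-3-ene F8. NBS in THF/H2O gives the trans-bromohydrin F9. K2CO3 in acetone gives the syn-epoxide F10. 2,6-Dimethylbenzenethiol with Sc(OTf)3 (cat.) opens F10 at the benzylic C4 with inversion and gives 15 directly (3α-OH, 4β-sulfanyl); 8 and 14 are bypassed.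

Step 9. The cation from 11 can alkylate C6 of a second molecule of 11 or of the product (oligomers). The all-cis 4α-OH is also the slower-ionising epimer, and C-alkylation competes with reversible ether formation.

Fallback, setting out from 11 and coming back at 18: block the self-reactive position first. NBS (1.05 equiv), CH2Cl2, −40 °C brominates 11 at C6 to give the 6-bromo diol F11. Sc(OTf)3-catalysed coupling of F11 with 15 (now 1.3 equiv) gives the bromo dimer thioether F12. AgBF4 and 2,6-di-tert-butylpyridine in THF/H2O give the bromo dimer diol F13. H2, Pd(OH)2/C, Et3N, THF/H2O removes the bromine together with the seven benzyl groups and gives 18.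

**Further compounds**

F1 | step 6 | (±)-7,8-bis(benzyloxy)-2-[4-(benzyloxy)phenyl]chroman-4-one, (2S) enantiomer drawn | O=C1C[C@@H](c2ccc(OCc3ccccc3)cc2)Oc2c1ccc(OCc1ccccc1)c2OCc1ccccc1
F2 | step 6 | (2S,4S)-7,8-bis(benzyloxy)-2-[4-(benzyloxy)phenyl]chroman-4-ol (2,4-cis) | O[C@H]1C[C@@H](c2ccc(OCc3ccccc3)cc2)Oc2c1ccc(OCc1ccccc1)c2OCc1ccccc1
F3 | step 6 | (2S)-7,8-bis(benzyloxy)-2-[4-(benzyloxy)phenyl]-2H-chromene | C1=C[C@@H](c2ccc(OCc3ccccc3)cc2)Oc2c1ccc(OCc1ccccc1)c2OCc1ccccc1
F4 | step 6 | (2R,3S,4R)-7,8-bis(benzyloxy)-2-[4-(benzyloxy)phenyl]-3-bromochroman-4-ol (2-aryl α, 3-Br β, 4-OH α) | O[C@H]1[C@H](Br)[C@@H](c2ccc(OCc3ccccc3)cc2)Oc2c1ccc(OCc1ccccc1)c2OCc1ccccc1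
F5 | step 6 | (2R)-7,8-bis(benzyloxy)-2-[4-(benzyloxy)phenyl]-3,4-epoxychromane, oxirane oxygen α, cis to the 2-aryl group | O1[C@@H]2c3ccc(OCc4ccccc4)c(OCc4ccccc4)c3O[C@H](c3ccc(OCc4ccccc4)cc3)[C@H]12
F6 | step 7 | (±)-7,8-bis(benzyloxy)-2-[3,4-bis(benzyloxy)phenyl]chroman-4-one, (2S) enantiomer drawn | O=C1C[C@@H](c2ccc(OCc3ccccc3)c(OCc3ccccc3)c2)Oc2c1ccc(OCc1ccccc1)c2OCc1ccccc1
F7 | step 7 | (2S,4S)-7,8-bis(benzyloxy)-2-[3,4-bis(benzyloxy)phenyl]chroman-4-ol (2,4-cis) | O[C@H]1C[C@@H](c2ccc(OCc3ccccc3)c(OCc3ccccc3)c2)Oc2c1ccc(OCc1ccccc1)c2OCc1ccccc1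
F8 | step 7 | (2S)-7,8-bis(benzyloxy)-2-[3,4-bis(benzyloxy)phenyl]-2H-chromene | C1=C[C@@H](c2ccc(OCc3ccccc3)c(OCc3ccccc3)c2)Oc2c1ccc(OCc1ccccc1)c2OCc1ccccc1
F9 | step 7 | (2R,3S,4R)-7,8-bis(benzyloxy)-2-[3,4-bis(benzyloxy)phenyl]-3-bromochroman-4-ol (2-aryl α, 3-Br β, 4-OH α) | O[C@H]1[C@H](Br)[C@@H](c2ccc(OCc3ccccc3)c(OCc3ccccc3)c2)Oc2c1ccc(OCc1ccccc1)c2OCc1ccccc1
F10 | step 7 | (2R)-7,8-bis(benzyloxy)-2-[3,4-bis(benzyloxy)phenyl]-3,4-epoxychromane, oxirane oxygen α, cis to the 2-aryl group | O1[C@@H]2c3ccc(OCc4ccccc4)c(OCc4ccccc4)c3O[C@H](c3ccc(OCc4ccccc4)c(OCc4ccccc4)c3)[C@H]12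
F11 | step 9 | (2R,3R,4R)-6-bromo-7,8-bis(benzyloxy)-2-[4-(benzyloxy)phenyl]-3,4-dihydro-2H-chromene-3,4-diol | O[C@H]1[C@@H](O)[C@@H](c2ccc(OCc3ccccc3)cc2)Oc2c1cc(Br)c(OCc1ccccc1)c2OCc1ccccc1
F12 | step 9 | analogue of 16 with bromine on C6 of the upper unit, same configuration at all six stereocentres | c1ccccc1COc1ccc([C@H]2Oc3c(cc(Br)c(OCc5ccccc5)c3OCc3ccccc3)[C@H](c3cc4c(c(OCc5ccccc5)c3OCc3ccccc3)O[C@H](c3ccc(OCc5ccccc5)c(OCc5ccccc5)c3)[C@H](O)[C@H]4Sc3c(C)cccc3C)[C@H]2O)cc1
F13 | step 9 | analogue of 17 with bromine on C6 of the upper unit, same configuration at all six stereocentres | c1ccccc1COc1ccc([C@H]2Oc3c(cc(Br)c(OCc5ccccc5)c3OCc3ccccc3)[C@H](c3cc4c(c(OCc5ccccc5)c3OCc3ccccc3)O[C@H](c3ccc(OCc5ccccc5)c(OCc5ccccc5)c3)[C@H](O)[C@H]4O)[C@H]2O)cc1
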